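## Structural features

The target is an achiral open-chain hexamer: six benzene rings (A to F) joined only by five diaryl ether oxygens, with no carbon–carbon bond between rings. It has no stereocentre, so no stereocentres stand next to each other and none has to be set. Ring A is a phloroglucinol with hydroxyls on C1, C3 and C5 and the ether oxygen on C2; rings B to E are 1,3-dihydroxybenzenes with one ether oxygen on C2 and the other on C5; ring F is a 3,4,5-trihydroxyphenyl group bound through C1. Each ether oxygen thus links C2 of one ring to C5 of the next (C1 for ring F). The fourteen free phenols sit on 1,2,3,5-tetraoxygenated rings, so the compound is very electron-rich: as a phenolate it is oxidised by air to quinones, and its free ring positions are strong carbon nucleophiles. The real difficulty is the five aryl–oxygen bonds at C2 of rings A to E: each lies on a carbon with two oxygenated ortho neighbours on an electron-rich ring, the worst case for copper- or palladium-mediated etherification, and the same bond must be made five times without erosion. The key step exploits the fact that C1 and C3 of rings A to E, the ten carbons ortho to the ether carbons, all carry hydroxyls: as formyl groups they first make C2 the doubly activated site of a nucleophilic aromatic substitution and are then exchanged for hydroxyls by oxygen insertion. Ring F has no oxygen ortho to its ether carbon and can only enter as the nucleophile, which fixes chain growth from F towards A.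

## Logic of the disconnections

**21 from 20.** The four benzylic carbon–oxygen bonds (one on the C5 oxygen of ring A, three on ring F) are cut. Hydrogenolysis is neutral and reducing, the only kind of last step a fourteen-fold polyphenol tolerates, and it leaves the five diaryl ethers alone. The gain is that every step before it handles a compound with four fewer free phenols and no phenol on ring F. The forward step must go to completion on all four ethers and the product must be isolated without contact with air or base.

**20 from 18 through 19.** Ten carbon–oxygen bonds, at C1 and C3 of rings A to E, are cut and each oxygen is replaced by a formyl carbon. This turns an air-sensitive decaol into a robust, electron-poor deca-aldehyde and makes every ether carbon C2 a former SNAr site. The gain is that all ten hydroxyls are installed in one operation at the end, with no protecting group on any of them. The demand is severe: aryl migration must win at all ten Criegee adducts, the peracid must spare ring F and the benzyl ethers, and no phenol may be liberated while oxidant is present. For that reason the formates of 19 are kept intact until the peracid is reduced and are then cleaved with acid, not base. The benzyl ether on ring A is kept so that no acetal has to be cleaved on the electron-rich decaol.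

**18 from 17 and 6.** The bond from C2 of ring A to the ether oxygen is cut. C2 of 6 carries fluorine between two formyl groups, so the bond forms by addition–elimination. The gain is one ring and a return to the repeating series. The forward step needs the phenoxide of 17 to attack the C–F carbon of 6 faster than the aryloxy-bearing C2 carbons of rings B to E, which are activated in the same way. This is why the phenoxide is always the limiting partner and the fluoride is in slight excess.

**17 back to 9 and four molecules of 5 (through 16, 15, 14, 13, 12, 11 and 10).** In each of four identical cycles the C2–oxygen bond of the newest ring and the oxygen–CH2OMe bond on its C5 oxygen are cut. Each cycle removes one ring and uses the same two reactions, so only one building block, 5, is needed for rings B to E. The acetal on 5 must survive carbonate, fluoride and DMF and must come off in aqueous acid without harm to formyl groups, benzyl ethers or diaryl ethers. All four removals take place on electron-poor polyaldehydes, where the released formaldehyde finds no nucleophilic arene except the flanked positions of ring F.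

**9 from 7 through 8.** The phenolic carbon–oxygen bond is cut back to a formyl carbon. The catalogue aldehyde 7 becomes the ring F nucleophile in one operation and serves as a small-scale rehearsal of the key step; the para benzyloxy donor makes this oxidation unproblematic.

**5 and 6 from 4.** The oxygen–alkyl bonds are cut. One phenol serves both the repeating unit and the ring A unit. The alkylations must outrun self-condensation, because the phenoxide of 4 is a nucleophile and 5 and 6 are activated fluorides.

**4 from 1 through 3 and 2.** The two formyl C=O bonds are traced to dibromomethyl and then methyl groups, and the phenol is masked as an acetate. The fluorine and the oxygen are already in place in 1, so only the oxidation level of two carbons changes. The bromination must stop at two bromines per carbon, and the hydrolysis must run without base so that the activated C–F bond survives.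

## Other disconnections considered

**Alternative 1:** The cut takes out at once the four ether bonds from the oxygens of rings A, B, C and D to C5 of rings B, C, D and E. The undecamethyl pentamer phenol A3 then falls apart into one molecule of 2,4,6-trimethoxyphenol A2 as chain starter and four molecules of syringic acid A1. The forward key step would be anodic oxidation of A2 with four equivalents of A1. The oxidised phenol oxygen bonds to the carboxyl-bearing para carbon of A1, decarboxylation restores the aromatic ring and leaves a new terminal phenol, and the sequence repeats.

- In its favour: the oxygenation pattern of rings A to E is bought complete, and no activating group has to be introduced and later converted. Both ortho positions of every phenol are blocked, so carbon–carbon coupling is shut out.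
- Where it is better or equal: on step economy it is clearly the better plan, one operation from two catalogue compounds against fifteen steps to 18. In forming only carbon–oxygen bonds the two plans are equal.
- Against it here: the process is a chain growth with no built-in stop, so A3 would be one member of a distribution that also holds oligomers of A1 alone. Each product is oxidised more easily than A1 and A2, which invites over-oxidation. The para methoxy group of A2 can be lost on oxidation with quinone formation.
- What remains unsolved: ring F must still be attached to the phenol oxygen of A3, which lies between two methoxy groups, exactly the hindered bond type that makes the target difficult. Fourteen methyl ethers would then need a strong Lewis acid, a harsher end than hydrogenolysis.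
- Comparison: the chosen plan adds exactly one ring per substitution event and can be checked after every cycle. The anodic route depends on small differences in oxidation potential and coupling rate. The chosen plan is longer but controllable; the alternative is shorter but statistical.

**Alternative 2:** The cut opens ring D at three carbon–carbon bonds (C1–C2, C3–C4 and C6–C1). This leaves the cyclobutenone A4, which carries rings A–B–C on the oxygen at its C3, and the siloxyalkyne A5, which carries rings E–F on the oxygen of its second alkyne carbon. On heating, A4 should open to a vinylketene that adds to A5 in a [2+2] manner. A 4π opening of the new cyclobutenone, 6π closure of the dienylketene and tautomerisation would give the hexamer A6, with ring D as a resorcinol bearing one free and one silylated hydroxyl.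

- Where it is better or equal: the plan is convergent, joining a trimer and a dimer in the step that also creates a ring, which is better than the linear growth of the chosen plan. The key event is thermal and neutral, with no base, no oxidant and no migration-selectivity question, so on chemoselectivity of that event it is also the better. The placement of the ring D oxygens is as certain as in the chosen plan (equal).
- Against it here: A5 is an acetylene with oxygen on both carbons, a type for which no reliable preparation can be assumed and which is expected to be very labile. The regiochemistry of the [2+2] step rests on the small difference between a siloxy and an aryloxy donor. A4 and A5 already contain three of the five hindered diaryl ethers, for which this disconnection offers nothing, so the central problem only moves into the fragments.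
- End game and step count: thirteen methyl ethers and a silyl ether again call for a strong Lewis acid. The route cannot be shorter than the chosen one, because each fragment needs its own ether syntheses plus the four-carbon and two-carbon units.

**Alternative 3:** The cut breaks the C1–C2 bond of ring A and unfolds the ring into the methyl 6-aryloxy-3,5-dioxohexanoate A7, whose C6 carries the ring B oxygen (aryl = 4-benzyloxy-3,5-dimethoxyphenyl). Strong base would convert A7 into its polyanion. C6 then attacks the ester carbon in a Claisen condensation that closes the six-membered ring, and the cyclohexane-1,3,5-trione enolises to the ring A–B dimer A8.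

- Where it is better or equal: the hindered oxygen–C2 bond of ring A is never made on an arene. It comes from ordinary alkylation of a phenol oxygen by an α-halo carbonyl unit before the ring exists, which is better than any aromatic substitution, the chosen one included. Ring A also arrives with three free hydroxyls and no redox or deprotection step, which for this one ring is better than the formyl detour.
- Against it here: one application makes one ring of six, and the easiest one. To repeat it, the C5 hydroxyl of a free phloroglucinol such as A8 would have to be alkylated selectively in every round and then extended and cyclised. That is three or four steps per ring, with a protecting-group problem that grows with the chain.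
- Mechanistic weakness: the cyclisation needs the least acidic position (C6) to act as the nucleophile, and closure through the C5 enol oxygen to a pyranone competes.
- Comparison: the chosen plan needs two steps per ring of one repeated type and postpones all fragile phenols to the end. The alternative exposes free polyphenols to strong base from the first ring on. On step economy and robustness the chosen plan is the stronger; on how the hindered ether bond is formed, the alternative is at least its equal.

Key step: step 16

Remark on the chemistry: in rings A to E the ether carbon between the two hydroxyl-bearing carbons is called C2, and C5 carries the second ether oxygen (the third hydroxyl in ring A). Compounds 1 and 7 and all reagents are taken as catalogue materials, and equivalents of mCPBA refer to active peracid. The structures of 18 and 20 were checked atom by atom against 21 (C36H26O19, fourteen hydroxyls, five ether oxygens) and are consistent with it.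

## Route

Step 1
Reactants: 1 4-fluoro-3,5-dimethylphenol
Product: 2 4-fluoro-3,5-dimethylphenyl acetate
Conditions: Ac2O, pyridine, DMAP (cat.), CH2Cl2, 0 °C to rt
Reagents that add atoms: acetic anhydride, CC(=O)OC(C)=O
Why: O-Acylation of a phenol (nucleophilic acyl substitution). The acetate removes the free phenol, which would be brominated on the ring and would quench the radical chain in step 2.

Step 2
Reactants: 2 4-fluoro-3,5-dimethylphenyl acetate
Product: 3 3,5-bis(dibromomethyl)-4-fluorophenyl acetate
Conditions: NBS (4.4 equiv), AIBN (cat.), PhCF3, reflux
Reagents that add atoms: N-bromosuccinimide, O=C1CCC(=O)N1Br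
Why: Wohl–Ziegler radical bromination of the two benzylic methyl groups. Each carbon takes two bromines, a third being disfavoured sterically and by the polar effect of two bromines next to an ortho fluorine, and the acetoxy- and fluoro-substituted ring resists ionic bromination.

Step 3
Reactants: 3 3,5-bis(dibromomethyl)-4-fluorophenyl acetate
Product: 4 2-fluoro-5-hydroxybenzene-1,3-dicarbaldehyde
Conditions: HCO2H/H2O (9:1), reflux; then H2O, 60 °C
Reagents that add atoms: water, O
Why: Solvolysis of the two benzylic gem-dibromides (ionisation, capture by water or formate, loss of HBr) gives the formyl groups, and the HBr formed cleaves the aryl acetate by acid-catalysed hydrolysis in the same pot. The medium stays acidic, so the C–F bond, now flanked by two formyl groups, meets neither hydroxide nor phenoxide.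

Step 4
Reactants: 4 2-fluoro-5-hydroxybenzene-1,3-dicarbaldehyde
Product: 5 2-fluoro-5-(methoxymethoxy)benzene-1,3-dicarbaldehyde
Conditions: MOMCl, i-Pr2NEt (added last, slowly), CH2Cl2, 0 °C
Reagents that add atoms: chloromethyl methyl ether, COCCl
Why: O-Alkylation of the phenol by the oxocarbenium-like chloromethyl ether, which captures the ammonium phenoxide at 0 °C before it can attack the activated C–F bond of a second molecule. The MOM acetal tolerates carbonate, fluoride and DMF in the couplings and is removed later by aqueous acid.

Step 5
Reactants: 4 2-fluoro-5-hydroxybenzene-1,3-dicarbaldehyde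
Product: 6 5-(benzyloxy)-2-fluorobenzene-1,3-dicarbaldehyde
Conditions: BnBr (excess), K2CO3, acetone, rt, slow addition of 4
Reagents that add atoms: benzyl bromide, BrCc1ccccc1
Why: Williamson ether synthesis; 4 is added slowly to excess benzyl bromide so that benzylation outruns intermolecular SNAr, which is slow in acetone. The benzyl ether is chosen for ring A because it leaves together with the ring F benzyl ethers in the last step.

Step 6
Reactants: 7 3,4,5-tris(benzyloxy)benzaldehyde
Product: 9 3,4,5-tris(benzyloxy)phenol, via aryl formate 8 (not isolated)
Conditions: mCPBA, CH2Cl2, 0 °C to rt; aq Na2SO3; then K2CO3 (cat.), MeOH, rt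
Reagents that add atoms: 3-chloroperoxybenzoic acid (mCPBA), OOC(=O)c1cccc(Cl)c1
Why: Dakin-type Baeyer–Villiger oxidation; the para benzyloxy donor makes aryl migration in the Criegee adduct dominant, and the formate 8 is cleaved by base-catalysed transesterification with methanol.

Step 7
Reactants: 9 3,4,5-tris(benzyloxy)phenol; 5 2-fluoro-5-(methoxymethoxy)benzene-1,3-dicarbaldehyde
Product: 10 ring E–F dimer MOM ether
Conditions: K2CO3, 4 Å MS, DMF, rt
Reagents that add atoms: none
Why: Nucleophilic aromatic substitution by addition–elimination: the phenoxide of 9 adds to the fluorine-bearing carbon of 5, the Meisenheimer adduct is stabilised by both ortho formyl groups, and fluoride leaves. Fluorine is the best leaving group for this mechanism and 9 is an electron-rich, unhindered phenol, so the hindered ether should form at room temperature.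

Step 8
Reactants: 10 ring E–F dimer MOM ether
Product: 11 ring E–F dimer phenol
Conditions: 3 M aq HCl, THF, 50 °C
Reagents that add atoms: none
Why: Acid-catalysed hydrolysis of the MOM acetal; aryl benzyl ethers, the diaryl ether and the formyl groups are inert to dilute aqueous HCl, and the water present keeps the aldehydes from being trapped as acetals. The released formaldehyde stays dilute and hydrated, and ring E is too electron-poor to be alkylated by it.

Step 9
Reactants: 11 ring E–F dimer phenol; 5 2-fluoro-5-(methoxymethoxy)benzene-1,3-dicarbaldehyde
Product: 12 ring D–E–F trimer MOM ether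
Conditions: K2CO3, 4 Å MS, DMF, rt to 40 °C
Reagents that add atoms: none
Why: The same SNAr as in step 7; the phenoxide of 11 is less basic because of its two meta formyl groups but is unhindered. It is the limiting partner and 5 is in slight excess, so it is consumed at the far more reactive C–F carbon before it can exchange with the aryloxy group on the activated C2 of ring E.

Step 10
Reactants: 12 ring D–E–F trimer MOM ether
Product: 13 ring D–E–F trimer phenol
Conditions: 3 M aq HCl, THF, 50 °C
Reagents that add atoms: none
Why: Acid-catalysed MOM acetal hydrolysis as in step 8; nothing else in the molecule is acid-labile under these dilute aqueous conditions.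

Step 11
Reactants: 13 ring D–E–F trimer phenol; 5 2-fluoro-5-(methoxymethoxy)benzene-1,3-dicarbaldehyde
Product: 14 ring C–D–E–F tetramer MOM ether
Conditions: K2CO3, 4 Å MS, DMF, rt to 40 °C
Reagents that add atoms: none
Why: SNAr by addition–elimination as in step 9; the reacting phenoxide has the same local structure as that of 11, so the reactivity should carry over, and fluoride remains the only good leaving group offered to it.

Step 12
Reactants: 14 ring C–D–E–F tetramer MOM ether
Product: 15 ring C–D–E–F tetramer phenol
Conditions: 3 M aq HCl, THF, 50 °C
Reagents that add atoms: none
Why: Acid-catalysed MOM acetal hydrolysis as in step 8.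

Step 13
Reactants: 15 ring C–D–E–F tetramer phenol; 5 2-fluoro-5-(methoxymethoxy)benzene-1,3-dicarbaldehyde
Product: 16 ring B–C–D–E–F pentamer MOM ether
Conditions: K2CO3, 4 Å MS, DMF, rt to 40 °C
Reagents that add atoms: none
Why: SNAr by addition–elimination as in step 9, with the phenoxide again limiting and the temperature kept low to suppress aryloxide exchange at the internal activated carbons.

Step 14
Reactants: 16 ring B–C–D–E–F pentamer MOM ether
Product: 17 ring B–C–D–E–F pentamer phenol
Conditions: 3 M aq HCl, THF, 50 °C
Reagents that add atoms: none
Why: Acid-catalysed MOM acetal hydrolysis as in step 8.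

Step 15
Reactants: 17 ring B–C–D–E–F pentamer phenol; 6 5-(benzyloxy)-2-fluorobenzene-1,3-dicarbaldehyde
Product: 18 hexameric deca-aldehyde
Conditions: K2CO3, 4 Å MS, DMF, rt to 40 °C
Reagents that add atoms: none
Why: SNAr by addition–elimination at the doubly formyl-activated C–F carbon of 6, which closes the chain with ring A. The para benzyloxy group of 6 lowers the reactivity no more than the MOM-oxy group of 5 does, so the conditions of the earlier couplings should apply.

Step 16
Reactants: 18 hexameric deca-aldehyde
Product: 20 tetra-O-benzyl hexamer decaol, via deca-formate 19 (not isolated)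
Conditions: mCPBA (excess, in portions), CH2Cl2, 0 to 35 °C; aq Na2SO3, 0 °C; then 0.5 M HCl in degassed MeOH, THF, rt, Ar
Reagents that add atoms: 3-chloroperoxybenzoic acid (mCPBA), OOC(=O)c1cccc(Cl)c1
Why: Each formyl carbon adds the peracid to give a Criegee peroxy-hemiacetal, which collapses with migration of the ring carbon (C1 or C3) from carbon to oxygen and loss of 3-chlorobenzoate, so that every Ar–CHO becomes Ar–OCHO at the same position; once the excess peracid is reduced, acid-catalysed transesterification with methanol releases the ten phenols and methyl formate. The closest known reaction type is the Dakin-type Baeyer–Villiger oxidation of ortho-alkoxy and ortho-aryloxy benzaldehydes, together with the twofold Dakin oxidation of 2-oxygenated benzene-1,3-dicarbaldehydes; here it is asked to run ten times on one molecule. No ring is closed and no stereocentre is formed. The step needs aryl over hydride migration at all ten sites, and chemoselectivity for the formyl groups over the four benzyl ethers, the five diaryl ethers and ring F. Aryl migration is supported by the ether oxygen on C2, which is ortho to every formyl group, and by the acidic aprotic medium, since loss of the formyl hydrogen is the base-promoted path. Over-oxidation is held back because each new oxygen stays an electron-poor formate until the peracid is destroyed, and the methanolysis is run under acid and argon so that no phenolate meets air. The diaryl ethers have no reaction channel with a peracid, and ring F is comparable in electron density to the formate 8, which is expected to survive the same reagent in step 6.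

Step 17
Reactants: 20 tetra-O-benzyl hexamer decaol
Product: 21 2-[3,5-dihydroxy-4-[3,5-dihydroxy-4-[3,5-dihydroxy-4-[3,5-dihydroxy-4-(3,4,5-trihydroxyphenoxy)phenoxy]phenoxy]phenoxy]phenoxy]benzene-1,3,5-triol
Conditions: H2 (1 atm), Pd/C (10 wt% Pd), degassed THF/MeOH, rt; filtration under Ar
Reagents that add atoms: none
Why: Hydrogenolysis of four aryl benzyl ethers on palladium; diaryl ethers and the arene rings are not reduced at one atmosphere and room temperature. The neutral, reducing medium is the safest environment for the free polyphenol.

## Compound list

1 | 4-fluoro-3,5-dimethylphenol | Cc1cc(O)cc(C)c1F | starting material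
2 | 4-fluoro-3,5-dimethylphenyl acetate | CC(=O)Oc1cc(C)c(F)c(C)c1 | intermediate
3 | 3,5-bis(dibromomethyl)-4-fluorophenyl acetate | CC(=O)Oc1cc(C(Br)Br)c(F)c(C(Br)Br)c1 | intermediate
4 | 2-fluoro-5-hydroxybenzene-1,3-dicarbaldehyde | O=Cc1cc(O)cc(C=O)c1F | intermediate
5 | 2-fluoro-5-(methoxymethoxy)benzene-1,3-dicarbaldehyde | COCOc1cc(C=O)c(F)c(C=O)c1 | intermediate
6 | 5-(benzyloxy)-2-fluorobenzene-1,3-dicarbaldehyde | O=Cc1cc(OCc2ccccc2)cc(C=O)c1F | intermediate
7 | 3,4,5-tris(benzyloxy)benzaldehyde | O=Cc1cc(OCc2ccccc2)c(OCc2ccccc2)c(OCc2ccccc2)c1 | starting material
8 | 3,4,5-tris(benzyloxy)phenyl formate | O=COc1cc(OCc2ccccc2)c(OCc2ccccc2)c(OCc2ccccc2)c1 | intermediate (not isolated)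
9 | 3,4,5-tris(benzyloxy)phenol | Oc1cc(OCc2ccccc2)c(OCc2ccccc2)c(OCc2ccccc2)c1 | intermediate
10 | ring E–F dimer MOM ether: 5-(methoxymethoxy)-2-[3,4,5-tris(benzyloxy)phenoxy]benzene-1,3-dicarbaldehyde | COCOc1cc(C=O)c(Oc2cc(OCc3ccccc3)c(OCc3ccccc3)c(OCc3ccccc3)c2)c(C=O)c1 | intermediate
11 | ring E–F dimer phenol: 5-hydroxy-2-[3,4,5-tris(benzyloxy)phenoxy]benzene-1,3-dicarbaldehyde | Oc1cc(C=O)c(Oc2cc(OCc3ccccc3)c(OCc3ccccc3)c(OCc3ccccc3)c2)c(C=O)c1 | intermediate
12 | ring D–E–F trimer MOM ether: 2-{3,5-diformyl-4-[3,4,5-tris(benzyloxy)phenoxy]phenoxy}-5-(methoxymethoxy)benzene-1,3-dicarbaldehyde | COCOc1cc(C=O)c(Oc2cc(C=O)c(Oc3cc(OCc4ccccc4)c(OCc4ccccc4)c(OCc4ccccc4)c3)c(C=O)c2)c(C=O)c1 | intermediate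
13 | ring D–E–F trimer phenol: as 12 with a free hydroxyl in place of the MOM ether | Oc1cc(C=O)c(Oc2cc(C=O)c(Oc3cc(OCc4ccccc4)c(OCc4ccccc4)c(OCc4ccccc4)c3)c(C=O)c2)c(C=O)c1 | intermediate
14 | ring C–D–E–F tetramer MOM ether: rings C, D and E are benzene-1,3-dicarbaldehydes, each bound through its C2 oxygen to C5 of the next ring towards F (C1 of ring F), ring F is 3,4,5-tris(benzyloxy)phenyl, and the C5 oxygen of ring C is a MOM ether | COCOc1cc(C=O)c(Oc2cc(C=O)c(Oc3cc(C=O)c(Oc4cc(OCc5ccccc5)c(OCc5ccccc5)c(OCc5ccccc5)c4)c(C=O)c3)c(C=O)c2)c(C=O)c1 | intermediate
15 | ring C–D–E–F tetramer phenol: as 14 with a free hydroxyl on C5 of ring C | Oc1cc(C=O)c(Oc2cc(C=O)c(Oc3cc(C=O)c(Oc4cc(OCc5ccccc5)c(OCc5ccccc5)c(OCc5ccccc5)c4)c(C=O)c3)c(C=O)c2)c(C=O)c1 | intermediate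
16 | ring B–C–D–E–F pentamer MOM ether: as 14 with one more benzene-1,3-dicarbaldehyde ring (ring B), MOM ether on the C5 oxygen of ring B | COCOc1cc(C=O)c(Oc2cc(C=O)c(Oc3cc(C=O)c(Oc4cc(C=O)c(Oc5cc(OCc6ccccc6)c(OCc6ccccc6)c(OCc6ccccc6)c5)c(C=O)c4)c(C=O)c3)c(C=O)c2)c(C=O)c1 | intermediate
17 | ring B–C–D–E–F pentamer phenol: as 16 with a free hydroxyl on C5 of ring B (octa-aldehyde) | Oc1cc(C=O)c(Oc2cc(C=O)c(Oc3cc(C=O)c(Oc4cc(C=O)c(Oc5cc(OCc6ccccc6)c(OCc6ccccc6)c(OCc6ccccc6)c5)c(C=O)c4)c(C=O)c3)c(C=O)c2)c(C=O)c1 | intermediate
18 | hexameric deca-aldehyde: ring A 4-(benzyloxy)-2,6-diformylphenoxy, rings B to E 2,6-diformyl-1,4-phenylenedioxy, ring F 3,4,5-tris(benzyloxy)phenyl | O=Cc1cc(OCc2ccccc2)cc(C=O)c1Oc1cc(C=O)c(Oc2cc(C=O)c(Oc3cc(C=O)c(Oc4cc(C=O)c(Oc5cc(OCc6ccccc6)c(OCc6ccccc6)c(OCc6ccccc6)c5)c(C=O)c4)c(C=O)c3)c(C=O)c2)c(C=O)c1 | intermediate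
19 | deca-formate: 18 with each of the ten formyl groups replaced by a formyloxy group | O=COc1cc(OCc2ccccc2)cc(OC=O)c1Oc1cc(OC=O)c(Oc2cc(OC=O)c(Oc3cc(OC=O)c(Oc4cc(OC=O)c(Oc5cc(OCc6ccccc6)c(OCc6ccccc6)c(OCc6ccccc6)c5)c(OC=O)c4)c(OC=O)c3)c(OC=O)c2)c(OC=O)c1 | intermediate (not isolated)
20 | tetra-O-benzyl hexamer decaol: free hydroxyls on C1 and C3 of rings A to E, benzyl ethers on the C5 oxygen of ring A and on the three oxygens of ring F | Oc1cc(OCc2ccccc2)cc(O)c1Oc1cc(O)c(Oc2cc(O)c(Oc3cc(O)c(Oc4cc(O)c(Oc5cc(OCc6ccccc6)c(OCc6ccccc6)c(OCc6ccccc6)c5)c(O)c4)c(O)c3)c(O)c2)c(O)c1 | intermediate
21 | 2-[3,5-dihydroxy-4-[3,5-dihydroxy-4-[3,5-dihydroxy-4-[3,5-dihydroxy-4-(3,4,5-trihydroxyphenoxy)phenoxy]phenoxy]phenoxy]phenoxy]benzene-1,3,5-triol (CNP0187343.0; achiral) | Oc1cc(O)c(Oc2cc(O)c(Oc3cc(O)c(Oc4cc(O)c(Oc5cc(O)c(Oc6cc(O)c(O)c(O)c6)c(O)c5)c(O)c4)c(O)c3)c(O)c2)c(O)c1 | target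

## Step count and least certain steps

Total step count: 17. Longest linear sequence: 15 steps (steps 1 to 4, then 7 to 17).

**Step 16 (key step).** The likeliest failure is loss of migration selectivity or of chemoselectivity at one or more of the ten sites. Each formyl group sits on a ring with a second acceptor meta to it, and its only conjugating donor is the ortho ether oxygen, which is twisted by its two ortho neighbours. Collapse of a Criegee adduct by hydride shift would then give a carboxylic acid, and one failure in ten spoils the material. A second process is premature loss of formates during long exposure to peracid, followed by oxidation of the freed phenols or of ring F to quinones. The fallback changes the migrating-group competition and uses known chemistry. From 18, tenfold addition of MeMgBr (THF, −78 to 0 °C) should give the decakis(1-hydroxyethyl) hexamer F1 as a mixture of diastereomers. Oxidation with Dess–Martin periodinane (CH2Cl2, rt) should give the deca-acetyl hexamer F2. Baeyer–Villiger oxidation of F2 (mCPBA, CF3CO2H cat., CH2Cl2) should give the deca-acetate F3, for which the only competitor to aryl migration is the much slower methyl migration. Acid methanolysis of F3 (HCl, degassed MeOH) comes back to the route at 20.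

**Step 15 (and, to a lesser degree, steps 9, 11 and 13).** The likeliest failure is aryloxide exchange. The phenoxide of 17 can attack the aryloxy-bearing C2 carbons of rings B to E of another molecule, which are activated by the same two formyl groups as the C–F carbon, and this scrambles chain lengths. The low nucleophilicity of the formyl-substituted phenoxide makes the wanted reaction slow enough for this to matter. The fallback switches the activation off where it is not wanted. From 17, acetalisation of all eight formyl groups (ethylene glycol, TsOH cat., toluene, Dean–Stark) should give the octakis(1,3-dioxolan-2-yl) pentamer phenol F4. Its phenoxide is more nucleophilic and its diaryl ethers are no longer activated. Coupling of F4 with 6 (K2CO3, DMF, rt) should give the hexamer F5, with dioxolanes on rings B to E and two formyl groups on ring A; the only exchange still possible is degenerate. Hydrolysis of F5 (3 M aq HCl, THF, rt) comes back to the route at 18.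

**Step 2.** The likeliest failure is incomplete or uneven bromination. The fourth bromine has to enter a hindered benzylic position next to fluorine, so mixtures of tri-, tetra- and pentabromides can result, and these carry through the hydrolysis as inseparable aldehyde mixtures. The fallback goes through the monobromide level and an oxidation instead of a hydrolysis. From 2, bromination with NBS (2.2 equiv, AIBN, PhCF3, reflux) should give 3,5-bis(bromomethyl)-4-fluorophenyl acetate F6, with over-brominated material brought back to F6 by diethyl phosphite and i-Pr2NEt (THF, 0 °C). Oxidation of F6 with 4-methylmorpholine N-oxide (MeCN, rt) should give 4-fluoro-3,5-diformylphenyl acetate F7. Acid deacetylation of F7 (3 M aq HCl, THF, 50 °C) comes back to the route at 4.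

**Step 17.** The likeliest failure is oxidative degradation during isolation: the fourteen-fold polyphenol is oxidised by air on the filter and on concentration, and it is too polar for ordinary chromatography, so partly debenzylated material cannot be removed. The fallback isolates the product in a protected, purifiable form. From 20, hydrogenolysis as in step 17 is followed by filtration under argon directly into Ac2O/pyridine, which should give the tetradecaacetate F8, stable to air and to chromatography. Acid methanolysis of F8 (HCl in degassed MeOH, 40 °C, Ar) and evaporation come back to the route at 21.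

## Further compounds

F1 | step 16 | decakis(1-hydroxyethyl) hexamer (18 with each CHO replaced by CH(OH)CH3; mixture of diastereomers, configuration not defined) | CC(O)c1cc(OCc2ccccc2)cc(C(C)O)c1Oc1cc(C(C)O)c(Oc2cc(C(C)O)c(Oc3cc(C(C)O)c(Oc4cc(C(C)O)c(Oc5cc(OCc6ccccc6)c(OCc6ccccc6)c(OCc6ccccc6)c5)c(C(C)O)c4)c(C(C)O)c3)c(C(C)O)c2)c(C(C)O)c1
F2 | step 16 | deca-acetyl hexamer (18 with each CHO replaced by COCH3) | CC(=O)c1cc(OCc2ccccc2)cc(C(C)=O)c1Oc1cc(C(C)=O)c(Oc2cc(C(C)=O)c(Oc3cc(C(C)=O)c(Oc4cc(C(C)=O)c(Oc5cc(OCc6ccccc6)c(OCc6ccccc6)c(OCc6ccccc6)c5)c(C(C)=O)c4)c(C(C)=O)c3)c(C(C)=O)c2)c(C(C)=O)c1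
F3 | step 16 | deca-acetate of 20 | CC(=O)Oc1cc(OCc2ccccc2)cc(OC(C)=O)c1Oc1cc(OC(C)=O)c(Oc2cc(OC(C)=O)c(Oc3cc(OC(C)=O)c(Oc4cc(OC(C)=O)c(Oc5cc(OCc6ccccc6)c(OCc6ccccc6)c(OCc6ccccc6)c5)c(OC(C)=O)c4)c(OC(C)=O)c3)c(OC(C)=O)c2)c(OC(C)=O)c1
F4 | step 15 | octakis(1,3-dioxolan-2-yl) pentamer phenol (17 with every CHO as its ethylene acetal) | Oc1cc(C7OCCO7)c(Oc2cc(C7OCCO7)c(Oc3cc(C7OCCO7)c(Oc4cc(C7OCCO7)c(Oc5cc(OCc6ccccc6)c(OCc6ccccc6)c(OCc6ccccc6)c5)c(C7OCCO7)c4)c(C7OCCO7)c3)c(C7OCCO7)c2)c(C7OCCO7)c1
F5 | step 15 | hexamer with two formyl groups on ring A and ethylene acetals on rings B to E | O=Cc1cc(OCc2ccccc2)cc(C=O)c1Oc1cc(C7OCCO7)c(Oc2cc(C7OCCO7)c(Oc3cc(C7OCCO7)c(Oc4cc(C7OCCO7)c(Oc5cc(OCc6ccccc6)c(OCc6ccccc6)c(OCc6ccccc6)c5)c(C7OCCO7)c4)c(C7OCCO7)c3)c(C7OCCO7)c2)c(C7OCCO7)c1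
F6 | step 2 | 3,5-bis(bromomethyl)-4-fluorophenyl acetate | CC(=O)Oc1cc(CBr)c(F)c(CBr)c1
F7 | step 2 | 4-fluoro-3,5-diformylphenyl acetate | CC(=O)Oc1cc(C=O)c(F)c(C=O)c1
F8 | step 17 | tetradecaacetate of 21 | CC(=O)Oc1cc(OC(C)=O)c(Oc2cc(OC(C)=O)c(Oc3cc(OC(C)=O)c(Oc4cc(OC(C)=O)c(Oc5cc(OC(C)=O)c(Oc6cc(OC(C)=O)c(OC(C)=O)c(OC(C)=O)c6)c(OC(C)=O)c5)c(OC(C)=O)c4)c(OC(C)=O)c3)c(OC(C)=O)c2)c(OC(C)=O)c1
A1 | alternative 1 | syringic acid (4-hydroxy-3,5-dimethoxybenzoic acid) | COc1cc(C(=O)O)cc(OC)c1O
A2 | alternative 1 | 2,4,6-trimethoxyphenol | COc1cc(OC)c(O)c(OC)c1
A3 | alternative 1 | undecamethyl ring A–B–C–D–E pentamer phenol | COc1cc(OC)c(Oc2cc(OC)c(Oc3cc(OC)c(Oc4cc(OC)c(Oc5cc(OC)c(O)c(OC)c5)c(OC)c4)c(OC)c3)c(OC)c2)c(OC)c1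
A4 | alternative 2 | 3-aryloxycyclobut-2-en-1-one carrying the heptamethyl ring A–B–C trimer on oxygen | COc1cc(OC)c(Oc2cc(OC)c(Oc3cc(OC)c(OC4=CC(=O)C4)c(OC)c3)c(OC)c2)c(OC)c1
A5 | alternative 2 | 1-aryloxy-2-(triisopropylsiloxy)acetylene carrying the pentamethyl ring E–F dimer on oxygen | CC(C)[Si](C(C)C)(C(C)C)OC#COc1cc(OC)c(Oc2cc(OC)c(OC)c(OC)c2)c(OC)c1
A6 | alternative 2 | hexamer with ring D as a mono-silylated resorcinol | COc1cc(OC)c(Oc2cc(OC)c(Oc3cc(OC)c(Oc4cc(O)c(Oc5cc(OC)c(Oc6cc(OC)c(OC)c(OC)c6)c(OC)c5)c(O[Si](C(C)C)(C(C)C)C(C)C)c4)c(OC)c3)c(OC)c2)c(OC)c1
A7 | alternative 3 | methyl 6-[4-(benzyloxy)-3,5-dimethoxyphenoxy]-3,5-dioxohexanoate | COC(=O)CC(=O)CC(=O)COc1cc(OC)c(OCc2ccccc2)c(OC)c1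
A8 | alternative 3 | 2-[4-(benzyloxy)-3,5-dimethoxyphenoxy]benzene-1,3,5-triol | Oc1cc(O)c(Oc2cc(OC)c(OCc3ccccc3)c(OC)c2)c(O)c1
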